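The linear C15 chain is numbered C1 (alkyne terminus) to C15 (ethyl terminus); O6 links C6 and C10, O13 links C7 and C13. The oxane (O6, C6–C10) and the oxocane (O13, C7–C13) share C7 and C10, and each new C–C bond lies next to a ring oxygen. Both bonds are therefore made from oxocarbenium ions of one acyclic, (R)-malate-derived bis-acetal. Tin tetrabromide ionises the C7 acetoxy ether and a tethered γ-alkoxyallylsilane closes the oxane (C6–C7). The anomeric C10 methoxy group then ionises and the vinyl group of the C7 ether closes the bridging oxocane (C10–C11) with bromide capture at C12. Two purchased stereocentres relay four new ones.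

Key step: step 9

Assumption: dimethyl (R)-malate 1, (2E)-3-(trimethylsilyl)prop-2-en-1-ol 5 and (3R)-pent-1-en-3-ol 10 are taken as commercial; the acetal centres C7 and C10 are carried as epimer mixtures because both are ionised in step 9.

Step 1
Reactants: 1 dimethyl (2R)-2-hydroxybutanedioate
Product: 2 dimethyl (2R)-2-[(triisopropylsilyl)oxy]butanedioate
Conditions: iPr3SiOTf, 2,6-lutidine, CH2Cl2, 0 °C
Reagents that add atoms: triisopropylsilyl trifluoromethanesulfonate, CC(C)[Si](C(C)C)(C(C)C)OS(=O)(=O)C(F)(F)F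
Why: Silylation of the secondary alcohol with a silyl triflate and a hindered base should protect the C9 oxygen without touching the stereocentre.

Step 2
Reactants: 2 dimethyl (2R)-2-[(triisopropylsilyl)oxy]butanedioate
Product: 3 methyl (3R)-4-oxo-3-[(triisopropylsilyl)oxy]butanoate
Conditions: iBu2AlH (1.05 equiv), CH2Cl2, −78 °C
Reagents that add atoms: none
Why: Half-reduction of an ester with iBu2AlH should occur at the more electrophilic ester next to the silyloxy group, whose tetrahedral aluminate is stable at −78 °C, so the distal ester survives.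

Step 3
Reactants: 3 methyl (3R)-4-oxo-3-[(triisopropylsilyl)oxy]butanoate
Product: 4 methyl (3R)-4,4-dimethoxy-3-[(triisopropylsilyl)oxy]butanoate
Conditions: HC(OMe)3, PPTS, MeOH, rt
Reagents that add atoms: trimethyl orthoformate, COC(OC)OC
Why: Acid-catalysed acetalisation with the orthoformate as water scavenger is mild enough to leave the silyl ether and the adjacent stereocentre intact.

Step 4
Reactants: 4 methyl (3R)-4,4-dimethoxy-3-[(triisopropylsilyl)oxy]butanoate; 5 (2E)-3-(trimethylsilyl)prop-2-en-1-ol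
Product: 7 methyl (3R)-4-methoxy-3-[(triisopropylsilyl)oxy]-4-{[(2E)-3-(trimethylsilyl)prop-2-en-1-yl]oxy}butanoate, via collidinium salt 6 (not isolated)
Conditions: Et3SiOTf, 2,4,6-collidine, CH2Cl2, 0 °C; then 5, 0 °C to rt
Reagents that add atoms: none
Why: Acetal exchange through the pyridinium-type salt formed from the dimethyl acetal and the silyl triflate should give the mixed acetal; the new acetal centre C10 forms unselectively, which is immaterial because it is ionised in step 9.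

Step 5
Reactants: 7 methyl (3R)-4-methoxy-3-[(triisopropylsilyl)oxy]-4-{[(2E)-3-(trimethylsilyl)prop-2-en-1-yl]oxy}butanoate
Product: 8 methyl (3R)-4-methoxy-3-[(triisopropylsilyl)oxy]-4-{[(1E)-3-(trimethylsilyl)prop-1-en-1-yl]oxy}butanoate
Conditions: [Ir(cod)(PMePh2)2]PF6 (2 mol %, H2-activated), THF, rt
Reagents that add atoms: none
Why: Iridium hydride catalysed 1,3-hydrogen shift of an allyl ether to the (E)-enol ether should move the double bond into conjugation with oxygen and so unveil the γ-alkoxyallylsilane.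

Step 6
Reactants: 8 methyl (3R)-4-methoxy-3-[(triisopropylsilyl)oxy]-4-{[(1E)-3-(trimethylsilyl)prop-1-en-1-yl]oxy}butanoate
Product: 9 (3R)-4-methoxy-3-[(triisopropylsilyl)oxy]-4-{[(1E)-3-(trimethylsilyl)prop-1-en-1-yl]oxy}butanoic acid
Conditions: LiOH, THF/H2O, 0 °C to rt; NaH2PO4 buffer work-up
Reagents that add atoms: lithium hydroxide, [Li+].[OH-]
Why: Saponification of the methyl ester with buffered work-up should leave the acid-labile acetal, the enol ether and the silyl ether intact.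

Step 7
Reactants: 9 (3R)-4-methoxy-3-[(triisopropylsilyl)oxy]-4-{[(1E)-3-(trimethylsilyl)prop-1-en-1-yl]oxy}butanoic acid; 10 (3R)-pent-1-en-3-ol
Product: 11 (3R)-pent-1-en-3-yl (3R)-4-methoxy-3-[(triisopropylsilyl)oxy]-4-{[(1E)-3-(trimethylsilyl)prop-1-en-1-yl]oxy}butanoate
Conditions: EDC, DMAP, CH2Cl2, 0 °C to rt
Reagents that add atoms: none
Why: Steglich-type carbodiimide esterification should join the acid to the purchased alcohol, bringing in C11–C15 and the C13 stereocentre unchanged.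

Step 8
Reactants: 11 (3R)-pent-1-en-3-yl (3R)-4-methoxy-3-[(triisopropylsilyl)oxy]-4-{[(1E)-3-(trimethylsilyl)prop-1-en-1-yl]oxy}butanoate
Product: 13 (3R)-4-methoxy-1-[(3R)-pent-1-en-3-yloxy]-3-[(triisopropylsilyl)oxy]-4-{[(1E)-3-(trimethylsilyl)prop-1-en-1-yl]oxy}butyl acetate, via aluminium hemiacetal 12 (not isolated)
Conditions: iBu2AlH, CH2Cl2, −78 °C; then pyridine, DMAP, Ac2O, −78 to −20 °C
Reagents that add atoms: acetic anhydride, CC(=O)OC(C)=O
Why: Reductive acetylation of the ester, in which the tetrahedral aluminium hemiacetal is trapped in situ by acetic anhydride, should give the α-acetoxy ether as C7 epimers that ionise to the same cation.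

Step 9
Reactants: 13 (3R)-4-methoxy-1-[(3R)-pent-1-en-3-yloxy]-3-[(triisopropylsilyl)oxy]-4-{[(1E)-3-(trimethylsilyl)prop-1-en-1-yl]oxy}butyl acetate
Product: 15 (1S,3R,4S,6R,8R,10R)-4-bromo-8-ethenyl-3-ethyl-10-[(triisopropylsilyl)oxy]-2,7-dioxabicyclo[4.2.2]decane, via methyl glycoside 14 (not isolated)
Conditions: SnBr4 (2.5 equiv), 2,6-di-tert-butyl-4-methylpyridine, CH2Cl2, −78 °C, then −20 °C; aq. NaHCO3
Reagents that add atoms: tin tetrabromide, Br[Sn](Br)(Br)Br
Why: Proposed new method: SnBr4 should first ionise the acetate at C7 to the oxocarbenium ion O13=C7, which is captured 6-exo by the γ-carbon C6 of the γ-alkoxyallylsilane with loss of silicon (the known Hosomi–Sakurai-type intramolecular allylation of α-acetoxy ethers), through a chair transition state with the C9 silyloxy group, the C7 ether and the new C6 vinyl group all equatorial, so that C9 sets C7 (1,3-cis) and C6 (2,3-trans) in methyl glycoside 14. On warming, the anomeric methoxy group at C10 should ionise and the oxocarbenium ion O6=C10 be attacked 8-endo-trig by the terminal carbon C11 of the vinyl group carried on O13. The closest known reaction types are Prins closures of eight-membered cyclic ethers and bromide-terminated Prins cyclisations promoted by tin or titanium bromides, but a bridging closure from a ring oxygen substituent onto a pyranosyl cation has not been shown. C10 is fixed because C11 can only arrive on the face that carries O13 (1,4-cis, trans to the C6 side chain), and C12 by bromide capture of the developing secondary cation anti to the new C10–C11 bond and away from the C13 ethyl group. The step needs the C7 acetate to ionise before the C10 acetal, which the better leaving group and the inductive deactivation of C10 by the C9 silyloxy group should secure. It also needs the vinyl group not to attack C7, which would be a disfavoured 5-endo closure.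

Step 10
Reactants: 15 (1S,3R,4S,6R,8R,10R)-4-bromo-8-ethenyl-3-ethyl-10-[(triisopropylsilyl)oxy]-2,7-dioxabicyclo[4.2.2]decane
Product: 17 2-{(1S,3R,4S,6R,8R,10R)-4-bromo-3-ethyl-10-[(triisopropylsilyl)oxy]-2,7-dioxabicyclo[4.2.2]decan-8-yl}ethanol, via alkylborane 16 (not isolated)
Conditions: 9-BBN, THF, 0 °C to rt; then H2O2, aq. NaOAc, 0 °C
Reagents that add atoms: hydrogen peroxide, OO
Why: Anti-Markovnikov hydroboration of the only alkene with 9-BBN and buffered oxidation of the alkylborane should give the primary alcohol and spare the secondary bromide.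

Step 11
Reactants: 17 2-{(1S,3R,4S,6R,8R,10R)-4-bromo-3-ethyl-10-[(triisopropylsilyl)oxy]-2,7-dioxabicyclo[4.2.2]decan-8-yl}ethanol
Product: 18 {(1S,3R,4S,6R,8R,10R)-4-bromo-3-ethyl-10-[(triisopropylsilyl)oxy]-2,7-dioxabicyclo[4.2.2]decan-8-yl}acetaldehyde
Conditions: Dess–Martin periodinane, NaHCO3, CH2Cl2, 0 °C to rt
Reagents that add atoms: none
Why: Dess–Martin oxidation of the primary alcohol under buffered, non-basic conditions should give the aldehyde without β-elimination of the ring oxygen.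

Step 12
Reactants: 18 {(1S,3R,4S,6R,8R,10R)-4-bromo-3-ethyl-10-[(triisopropylsilyl)oxy]-2,7-dioxabicyclo[4.2.2]decan-8-yl}acetaldehyde
Product: 19 (1S,3R,4S,6R,8R,10R)-4-bromo-3-ethyl-8-[(2E)-3-iodoprop-2-en-1-yl]-10-[(triisopropylsilyl)oxy]-2,7-dioxabicyclo[4.2.2]decane
Conditions: CrCl2, CHI3, THF, 0 °C to rt
Reagents that add atoms: iodoform, IC(I)I
Why: Takai olefination through the geminal dichromium species from CHI3 and divalent chromium should give the (E)-vinyl iodide selectively and leave the alkyl bromide alone.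

Step 13
Reactants: 19 (1S,3R,4S,6R,8R,10R)-4-bromo-3-ethyl-8-[(2E)-3-iodoprop-2-en-1-yl]-10-[(triisopropylsilyl)oxy]-2,7-dioxabicyclo[4.2.2]decane
Product: 20 (1S,3R,4S,6R,8R,10R)-4-bromo-3-ethyl-10-[(triisopropylsilyl)oxy]-8-[(2E)-5-(trimethylsilyl)pent-2-en-4-yn-1-yl]-2,7-dioxabicyclo[4.2.2]decane
Conditions: Me3SiC≡CH, Pd(PPh3)4, CuI, iPr2NH, rt
Reagents that add atoms: ethynyltrimethylsilane, C#C[Si](C)(C)C
Why: Sonogashira coupling of the vinyl iodide with the silylacetylene should build the enyne with retention of the (E) geometry.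

Step 14
Reactants: 20 (1S,3R,4S,6R,8R,10R)-4-bromo-3-ethyl-10-[(triisopropylsilyl)oxy]-8-[(2E)-5-(trimethylsilyl)pent-2-en-4-yn-1-yl]-2,7-dioxabicyclo[4.2.2]decane
Product: 21 (1S,3R,4S,6R,8R,10R)-4-bromo-3-ethyl-8-[(2E)-pent-2-en-4-yn-1-yl]-2,7-dioxabicyclo[4.2.2]decan-10-ol
Conditions: Bu4NF, AcOH, THF, rt
Reagents that add atoms: none
Why: Fluoride should cleave the alkynyl C–Si bond and the secondary silyl ether in one operation, with acetic acid buffering against elimination of the bromide.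

Step 15
Reactants: 21 (1S,3R,4S,6R,8R,10R)-4-bromo-3-ethyl-8-[(2E)-pent-2-en-4-yn-1-yl]-2,7-dioxabicyclo[4.2.2]decan-10-ol
Product: 22 (1S,3R,4S,6R,8R,10S)-4,10-dibromo-3-ethyl-8-[(2E)-pent-2-en-4-yn-1-yl]-2,7-dioxabicyclo[4.2.2]decane
Conditions: CBr4, PPh3, toluene, 60 °C
Reagents that add atoms: tetrabromomethane, BrC(Br)(Br)Br
Why: Appel bromination should displace the alkoxyphosphonium ion with bromide with inversion at C9, turning the (9R)-alcohol into the (9S)-bromide of the target.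

Compound list
1 | dimethyl (2R)-2-hydroxybutanedioate (dimethyl (R)-malate) | COC(=O)C[C@@H](O)C(=O)OC | starting material
2 | dimethyl (2R)-2-[(triisopropylsilyl)oxy]butanedioate | COC(=O)C[C@@H](O[Si](C(C)C)(C(C)C)C(C)C)C(=O)OC | intermediate
3 | methyl (3R)-4-oxo-3-[(triisopropylsilyl)oxy]butanoate | COC(=O)C[C@@H](O[Si](C(C)C)(C(C)C)C(C)C)C=O | intermediate
4 | methyl (3R)-4,4-dimethoxy-3-[(triisopropylsilyl)oxy]butanoate | COC(=O)C[C@@H](O[Si](C(C)C)(C(C)C)C(C)C)C(OC)OC | intermediate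
5 | (2E)-3-(trimethylsilyl)prop-2-en-1-ol | C[Si](C)(C)/C=C/CO | starting material
6 | 1-{(2R)-1,4-dimethoxy-4-oxo-2-[(triisopropylsilyl)oxy]butyl}-2,4,6-trimethylpyridinium trifluoromethanesulfonate (collidinium salt, C10 epimers) | COC(=O)C[C@@H](O[Si](C(C)C)(C(C)C)C(C)C)C(OC)[n+]1c(C)cc(C)cc1C.[O-]S(=O)(=O)C(F)(F)F | intermediate
7 | methyl (3R)-4-methoxy-3-[(triisopropylsilyl)oxy]-4-{[(2E)-3-(trimethylsilyl)prop-2-en-1-yl]oxy}butanoate (C4 epimers) | COC(=O)C[C@@H](O[Si](C(C)C)(C(C)C)C(C)C)C(OC)OC/C=C/[Si](C)(C)C | intermediate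
8 | methyl (3R)-4-methoxy-3-[(triisopropylsilyl)oxy]-4-{[(1E)-3-(trimethylsilyl)prop-1-en-1-yl]oxy}butanoate (C4 epimers) | COC(=O)C[C@@H](O[Si](C(C)C)(C(C)C)C(C)C)C(OC)O/C=C/C[Si](C)(C)C | intermediate
9 | (3R)-4-methoxy-3-[(triisopropylsilyl)oxy]-4-{[(1E)-3-(trimethylsilyl)prop-1-en-1-yl]oxy}butanoic acid (C4 epimers) | OC(=O)C[C@@H](O[Si](C(C)C)(C(C)C)C(C)C)C(OC)O/C=C/C[Si](C)(C)C | intermediate
10 | (3R)-pent-1-en-3-ol | CC[C@@H](O)C=C | starting material
11 | (3R)-pent-1-en-3-yl (3R)-4-methoxy-3-[(triisopropylsilyl)oxy]-4-{[(1E)-3-(trimethylsilyl)prop-1-en-1-yl]oxy}butanoate (C4 epimers) | CC[C@H](C=C)OC(=O)C[C@@H](O[Si](C(C)C)(C(C)C)C(C)C)C(OC)O/C=C/C[Si](C)(C)C | intermediate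
12 | diisobutylaluminium hemiacetal of 11 (C7 and C10 epimers; C9 R, C13 R) | CC[C@H](C=C)OC(O[Al](CC(C)C)CC(C)C)C[C@@H](O[Si](C(C)C)(C(C)C)C(C)C)C(OC)O/C=C/C[Si](C)(C)C | intermediate
13 | (3R)-4-methoxy-1-[(3R)-pent-1-en-3-yloxy]-3-[(triisopropylsilyl)oxy]-4-{[(1E)-3-(trimethylsilyl)prop-1-en-1-yl]oxy}butyl acetate (C1 and C4 epimers; chain C9 R, C13 R) | CC[C@H](C=C)OC(OC(C)=O)C[C@@H](O[Si](C(C)C)(C(C)C)C(C)C)C(OC)O/C=C/C[Si](C)(C)C | intermediate
14 | (2R,3S,5R)-2-ethenyl-6-methoxy-3-[(3R)-pent-1-en-3-yloxy]-5-[(triisopropylsilyl)oxy]oxane (C6 epimers; chain C6 R, C7 S, C9 R, C13 R) | C=C[C@H]1OC(OC)[C@H](O[Si](C(C)C)(C(C)C)C(C)C)C[C@@H]1O[C@H](CC)C=C | intermediate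
15 | (1S,3R,4S,6R,8R,10R)-4-bromo-8-ethenyl-3-ethyl-10-[(triisopropylsilyl)oxy]-2,7-dioxabicyclo[4.2.2]decane (chain 6R,7S,9R,10R,12S,13R) | C=C[C@H]1O[C@@H]2C[C@H](Br)[C@@H](CC)O[C@H]1C[C@H]2O[Si](C(C)C)(C(C)C)C(C)C | intermediate
16 | 9-(2-{(1S,3R,4S,6R,8R,10R)-4-bromo-3-ethyl-10-[(triisopropylsilyl)oxy]-2,7-dioxabicyclo[4.2.2]decan-8-yl}ethyl)-9-borabicyclo[3.3.1]nonane | C1CCC2CCCC1B2CC[C@H]3O[C@@H]4C[C@H](Br)[C@@H](CC)O[C@H]3C[C@H]4O[Si](C(C)C)(C(C)C)C(C)C | intermediate
17 | 2-{(1S,3R,4S,6R,8R,10R)-4-bromo-3-ethyl-10-[(triisopropylsilyl)oxy]-2,7-dioxabicyclo[4.2.2]decan-8-yl}ethanol | OCC[C@H]1O[C@@H]2C[C@H](Br)[C@@H](CC)O[C@H]1C[C@H]2O[Si](C(C)C)(C(C)C)C(C)C | intermediate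
18 | {(1S,3R,4S,6R,8R,10R)-4-bromo-3-ethyl-10-[(triisopropylsilyl)oxy]-2,7-dioxabicyclo[4.2.2]decan-8-yl}acetaldehyde | O=CC[C@H]1O[C@@H]2C[C@H](Br)[C@@H](CC)O[C@H]1C[C@H]2O[Si](C(C)C)(C(C)C)C(C)C | intermediate
19 | (1S,3R,4S,6R,8R,10R)-4-bromo-3-ethyl-8-[(2E)-3-iodoprop-2-en-1-yl]-10-[(triisopropylsilyl)oxy]-2,7-dioxabicyclo[4.2.2]decane | I/C=C/C[C@H]1O[C@@H]2C[C@H](Br)[C@@H](CC)O[C@H]1C[C@H]2O[Si](C(C)C)(C(C)C)C(C)C | intermediate
20 | (1S,3R,4S,6R,8R,10R)-4-bromo-3-ethyl-10-[(triisopropylsilyl)oxy]-8-[(2E)-5-(trimethylsilyl)pent-2-en-4-yn-1-yl]-2,7-dioxabicyclo[4.2.2]decane | C[Si](C)(C)C#C/C=C/C[C@H]1O[C@@H]2C[C@H](Br)[C@@H](CC)O[C@H]1C[C@H]2O[Si](C(C)C)(C(C)C)C(C)C | intermediate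
21 | (1S,3R,4S,6R,8R,10R)-4-bromo-3-ethyl-8-[(2E)-pent-2-en-4-yn-1-yl]-2,7-dioxabicyclo[4.2.2]decan-10-ol | C#C/C=C/C[C@H]1O[C@@H]2C[C@H](Br)[C@@H](CC)O[C@H]1C[C@H]2O | intermediate
22 | (1S,3R,4S,6R,8R,10S)-4,10-dibromo-3-ethyl-8-[(2E)-pent-2-en-4-yn-1-yl]-2,7-dioxabicyclo[4.2.2]decane (chain 6R,7S,9S,10R,12S,13R) | C#C/C=C/C[C@H]1O[C@@H]2C[C@H](Br)[C@@H](CC)O[C@H]1C[C@@H]2Br | target

Total step count: 15. Longest linear sequence: 15 steps (1 to 22).

Steps most likely to fail

Step 9 (proposed new method). The second closure may not keep pace with the first: the electron-poor vinyl group may attack the pyranosyl cation too slowly, so that elimination or reversible bromide trapping at C10 takes over. The C10 acetal may also ionise before the C7 acetate, the O13 allylic ether may fragment at the cation stage, and bromide capture at C12 may show poor facial selectivity. The fallback uses only known allylsilane–oxocarbenium closures; it sets out from acid 9 and returns at 15. Acid 9 is esterified (EDC, DMAP) with (3R)-2-[(trimethylsilyl)methyl]pent-1-en-3-ol F1, obtained from propanal and [3-(trimethylsilyl)prop-1-en-2-yl]magnesium bromide, CH2=C(CH2SiMe3)MgBr, followed by lipase resolution, to give the ester F2. Reductive acetylation as in step 8 gives the α-acetoxy ether F3. Me3SiOTf in CH2Cl2 should then effect two Hosomi–Sakurai closures, first C6–C7 and then C10–C11 by the much more nucleophilic allylsilane, to give the bicyclic diene F4 with an exocyclic methylene group at C12. The electron-rich 1,1-disubstituted alkene is epoxidised selectively with mCPBA to the spiro-epoxide F5, and periodic acid cleaves it to the ketone F6. NaBH4 should reduce from the face away from the C13 ethyl group to the (12R)-alcohol F7, and Appel bromination with inversion gives 15.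

Step 15. Displacement at C9 is hindered and flanked by the oxygen-bearing C10, so elimination towards C8 or C10 or participation of a ring oxygen may compete with clean inversion. The fallback sets out from 21 and returns at 22. The alcohol is converted into the isolable triflate F8 (Tf2O, pyridine, CH2Cl2, −20 °C), a far better leaving group, which is displaced by Bu4NBr in toluene at rt with inversion.

Step 2. Regioselectivity between the two ester groups may be lost under the bulky silyl ether, or over-reduction to the alcohol may occur. The fallback sets out from 1 and returns at 3. Hydroxyl-directed reduction of the ester next to the free hydroxyl group (BH3·SMe2, catalytic NaBH4, THF) gives methyl (3R)-3,4-dihydroxybutanoate F9. Selective silylation of the primary hydroxyl (tBuMe2SiCl, imidazole) gives the mono-silyl ether F10, and iPr3SiOTf with 2,6-lutidine gives the bis-silyl ether F11. PPTS in MeOH removes the primary silyl group to give the primary alcohol F12, and Dess–Martin oxidation gives 3.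

Further compounds
F1 | step 9 | (3R)-2-[(trimethylsilyl)methyl]pent-1-en-3-ol | CC[C@@H](O)C(=C)C[Si](C)(C)C
F2 | step 9 | (3R)-2-[(trimethylsilyl)methyl]pent-1-en-3-yl ester of acid 9 | CC[C@H](C(=C)C[Si](C)(C)C)OC(=O)C[C@@H](O[Si](C(C)C)(C(C)C)C(C)C)C(OC)O/C=C/C[Si](C)(C)C
F3 | step 9 | α-acetoxy ether from F2 (C7 and C10 epimers) | CC[C@H](C(=C)C[Si](C)(C)C)OC(OC(C)=O)C[C@@H](O[Si](C(C)C)(C(C)C)C(C)C)C(OC)O/C=C/C[Si](C)(C)C
F4 | step 9 | (1S,3R,6R,8R,10R)-8-ethenyl-3-ethyl-4-methylidene-10-[(triisopropylsilyl)oxy]-2,7-dioxabicyclo[4.2.2]decane | C=C[C@H]1O[C@@H]2CC(=C)[C@@H](CC)O[C@H]1C[C@H]2O[Si](C(C)C)(C(C)C)C(C)C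
F5 | step 9 | spiro-epoxide of F4 at C12 (epimers at the spiro carbon) | C=C[C@H]1O[C@@H]2CC3(CO3)[C@@H](CC)O[C@H]1C[C@H]2O[Si](C(C)C)(C(C)C)C(C)C
F6 | step 9 | (1S,3R,6R,8R,10R)-8-ethenyl-3-ethyl-10-[(triisopropylsilyl)oxy]-2,7-dioxabicyclo[4.2.2]decan-4-one | C=C[C@H]1O[C@@H]2CC(=O)[C@@H](CC)O[C@H]1C[C@H]2O[Si](C(C)C)(C(C)C)C(C)C
F7 | step 9 | (1S,3R,4R,6R,8R,10R)-8-ethenyl-3-ethyl-10-[(triisopropylsilyl)oxy]-2,7-dioxabicyclo[4.2.2]decan-4-ol | C=C[C@H]1O[C@@H]2C[C@@H](O)[C@@H](CC)O[C@H]1C[C@H]2O[Si](C(C)C)(C(C)C)C(C)C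
F8 | step 15 | (1S,3R,4S,6R,8R,10R)-4-bromo-3-ethyl-8-[(2E)-pent-2-en-4-yn-1-yl]-2,7-dioxabicyclo[4.2.2]decan-10-yl trifluoromethanesulfonate | C#C/C=C/C[C@H]1O[C@@H]2C[C@H](Br)[C@@H](CC)O[C@H]1C[C@H]2OS(=O)(=O)C(F)(F)F
F9 | step 2 | methyl (3R)-3,4-dihydroxybutanoate | COC(=O)C[C@@H](O)CO
F10 | step 2 | methyl (3R)-4-[(tert-butyldimethylsilyl)oxy]-3-hydroxybutanoate | COC(=O)C[C@@H](O)CO[Si](C)(C)C(C)(C)C
F11 | step 2 | methyl (3R)-4-[(tert-butyldimethylsilyl)oxy]-3-[(triisopropylsilyl)oxy]butanoate | COC(=O)C[C@@H](O[Si](C(C)C)(C(C)C)C(C)C)CO[Si](C)(C)C(C)(C)C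
F12 | step 2 | methyl (3R)-4-hydroxy-3-[(triisopropylsilyl)oxy]butanoate | COC(=O)C[C@@H](O[Si](C(C)C)(C(C)C)C(C)C)CO
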